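Start at early times, when the first D appears beside a full charge of E and you want to know where it will go.

| setting | ochre | violet | red | green |
|---|---|---|---|---|
| E | 0.20 M | 0.20 M | 0.20 M | 0.20 M |
| Z | 1.0 mM | 1.0 mM | 1.0 mM | 1.0 mM |
| temperature | 110 °C | 140 °C |  | 80 °C |
| time | 8.0 min | 8.0 min | 8.0 min | 8.0 min |
| remark |  |  | at 140 °C until 4.0 min, from then on at 80 °C |  |

    E → D (k1 = 0.0011 s⁻¹, Ea1 = 104 kJ mol⁻¹)
    Z + D → Z + J (k2 = 2.3 L mol⁻¹ s⁻¹, Ea2 = 53.0 kJ mol⁻¹)
    E + D → E.D (k3 = 0.016 L mol⁻¹ s⁻¹, Ea3 = 61.0 kJ mol⁻¹)
    (constants at 110 °C)

- a species is counted by the E in it: one E.D counts as two
- the constants hold at 110 °C; other temperatures follow from the activation energies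

- which flask leads in share of J in all that became J or E.D ("all alike" within 1.5 percentage points) (ochre / violet / red / green / all alike)
- share of J in all that became J or E.D, ochre
- share of J in all that became J or E.D, violet
- share of J in all that became J or E.D, red
- share of J in all that became J or E.D, green

Build the flask up one step at a time, and work with the fraction of E left. With the first step alone, that fraction after the full time is 96.8 % in green, 59.0 % in ochre and 0.351 % in violet.

Now add the catalysed step. Z comes back unchanged, so D decays pseudo-first-order, with a half-life of 1.50 min at violet's temperature and 20.6 min at green's. The share of J would be 100 %, though some D would still be waiting.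

Capture changes that number. Its rate scales with the E left, and each E.D counts twice, while D cancels from the comparison of the two routes. So define the crossover fraction as the catalysed constant times Z, divided by twice the capture constant times the E charged. It is the fraction of E left at which the two routes carry equal amounts of E at that moment. If x is the crossover fraction and e the fraction left, the momentary selectivity toward J is x/(x+e). Green has 44.5 %, ochre 35.9 % and violet 29.9 %.

Heat lowers the starting share, 23.0 % in violet against 30.8 % in green, because capture has the higher barrier. But violet's E crosses its x after about 1.71 min, by the first step alone, and red shares that heating until 4.0 min. After the change, red's D drains slowly because its half-life exceeds the time remaining, whereas violet's does not. I therefore commit to violet first and red second. For ochre I take the mean of its start and end selectivities, 32.1 %, and for green the same mean, 31.1 %, with the end values reckoned by the first step alone.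

The forecast names violet, with 34.4 % for ochre, 61 % for violet, 55.5 % for red and 31.5 % for green, on the ground that "the J share climbs as E runs down".

The simulation gives violet first, at 60.8 %, then red at 55.0 %, ochre at 34.5 % and green at 31.3 %.

Green held 96.4 % of its E at 8.00 min, so its crossover fraction gives a momentary selectivity of 31.6 % at that time, beside a share of 31.3 % over the whole run. Its neighbour differs in one setting, with Z at 2.5 × 10⁻⁴ M, a quarter of green's charge. The crossover fraction follows Z, so the neighbour's falls to 11.1 %. With 96.3 % of its E left, that gives a momentary selectivity of 10.3 %. The neighbour flask ended with J at 0.0973 % and E.D at 0.854 %, a share of 10.2 %.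

The rate constants were set for the occasion; no experiment stands behind them.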